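**Assumption:** gibberellic acid (GA3), a bulk fermentation product, is taken as the commercial starting material, so this is a semisynthesis in which the ring system is bought, not built.

## Retrosynthetic overview

1. GA79 ⇒ Δ1-olefin of the GA7 series. The C1–O and C2–O bonds are made last, in one syn-dihydroxylation on the β face, cis to the 3β-oxygen (key step), delivered by an osmium-binding glycinate ester on O3.
2. GA7 series ⇒ GA3 by radical removal of the bridgehead 13-OH through its oxalate. The O3 glycinate and a C7 silyl ester are the only protecting groups.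
3. Ring order: no ring is formed. Rings A–D and the 19,10-lactone (C3, C4, C5, C6, C8, C9, C10) come intact from GA3; only C13–H, C1–O and C2–O are made.

## Route

Step 1
Reactants: 1 gibberellic acid (GA3)
Product: 3 gibberellic acid 3-O-(N,N-dimethylglycinate) 7-(tert-butyldimethylsilyl) ester, via GA3 7-silyl ester 2 (not isolated)
Conditions: TBSCl (1.1 equiv), imidazole, DMF, 0 °C; then Me2NCH2CO2H, DIC, DMAP (cat.), 0 °C → rt, one pot
Reagents that add atoms: tert-butyldimethylsilyl chloride CC(C)(C)[Si](C)(C)Cl; N,N-dimethylglycine CN(C)CC(=O)O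
Why: The carboxylic acid silylates much faster than the hindered axial 3β-OH, and the following Steglich esterification acylates the secondary allylic 3β-OH while the bridgehead tertiary 13-OH stays free; no stereocentre is touched.

Step 2
Reactants: 3 gibberellic acid 3-O-(N,N-dimethylglycinate) 7-(tert-butyldimethylsilyl) ester
Product: 4 13-O-(methoxyoxalyl) derivative of 3
Conditions: MeO2CCOCl, pyridine, DMAP, CH2Cl2, 0 °C → rt
Reagents that add atoms: methyl chlorooxoacetate COC(=O)C(=O)Cl
Why: DMAP-catalysed acylation of the only free hydroxyl (bridgehead tertiary 13-OH) by the very electrophilic oxalyl chloride half-ester gives the radical-labile mixed oxalate; no stereocentre changes.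

Step 3
Reactants: 4 13-O-(methoxyoxalyl) derivative of 3
Product: 5 GA7 3-O-(N,N-dimethylglycinate) 7-(tert-butyldimethylsilyl) ester
Conditions: Bu3SnH, AIBN (cat.), PhMe, 110 °C
Reagents that add atoms: none
Why: Dolan–MacMillan oxalate variant of the Barton–McCombie radical deoxygenation: Bu3Sn• adds to the oxalate carbonyl, β-scission gives the C13 bridgehead radical (orthogonal to the 16-ene, so no allylic scrambling), and H-transfer from Bu3SnH can only occur with retention inside the bicyclo[3.2.1]octane cage, fixing C13–H.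

Step 4
Reactants: 5 GA7 3-O-(N,N-dimethylglycinate) 7-(tert-butyldimethylsilyl) ester
Product: 8 GA79, via cyclic osmate ester 6 (not isolated), via glycinate silyl ester diol 7 (not isolated)
Conditions: OsO4 (1.05 equiv), CH2Cl2 (2 mM), −78 → −20 °C; then aq Na2SO3, rt; then K2CO3, THF–H2O, 0 °C → rt; AcOH to pH 4
Reagents that add atoms: osmium tetroxide O=[Os](=O)(=O)=O
Why: Proposed new method: a tethered, ligand-gated osmium dihydroxylation – at low temperature in CH2Cl2 unligated OsO4 adds to alkenes only slowly while amine-bound OsO4 reacts orders of magnitude faster (amine-accelerated osmylation), and the only amine present is the glycinate NMe2 held on the 3β-oxygen, so activated Os(VIII) exists only over the β (exo) face of C1=C2 and adds through an eight-membered Os–N–CH2–C(=O)–O–C3–C2···O transition state, setting 1β-O and 2β-O cis to 3β-O (the α face carries the 19,10-lactone bridge), whereas the intrinsically more reactive 16-methylene can only be reached bimolecularly and is starved by the 2 mM dilution; sulfite then reduces the osmate and aqueous carbonate hydrolyses the base-labile α-amino ester and the silyl ester; closest known reaction types are the tethered aminohydroxylation of allylic carbamates, amine-accelerated stoichiometric osmylation and ester-borne reagent-directing groups in Rh/Cu chemistry.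

## Compound list

1 | gibberellic acid (GA3; 3β,13-dihydroxy-1,16-diene 19,10-lactone 7-acid) | C=C1C[C@]23C[C@@]1(O)CC[C@H]2[C@@]12OC(=O)[C@@](C)([C@H]1[C@@H]3C(=O)O)[C@@H](O)C=C2 | starting material
2 | GA3 7-(tert-butyldimethylsilyl) ester (3β-OH and 13-OH free) | C=C1C[C@]23C[C@@]1(O)CC[C@H]2[C@@]12OC(=O)[C@@](C)([C@H]1[C@@H]3C(=O)O[Si](C)(C)C(C)(C)C)[C@@H](O)C=C2 | intermediate
3 | GA3 3β-O-(N,N-dimethylglycinate) 7-(tert-butyldimethylsilyl) ester (13-OH free) | C=C1C[C@]23C[C@@]1(O)CC[C@H]2[C@@]12OC(=O)[C@@](C)([C@H]1[C@@H]3C(=O)O[Si](C)(C)C(C)(C)C)[C@@H](OC(=O)CN(C)C)C=C2 | intermediate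
4 | 13-O-(methoxyoxalyl) derivative of 3 | C=C1C[C@]23C[C@@]1(OC(=O)C(=O)OC)CC[C@H]2[C@@]12OC(=O)[C@@](C)([C@H]1[C@@H]3C(=O)O[Si](C)(C)C(C)(C)C)[C@@H](OC(=O)CN(C)C)C=C2 | intermediate
5 | GA7 3β-O-(N,N-dimethylglycinate) 7-(tert-butyldimethylsilyl) ester (13-H) | C=C1C[C@]23C[C@H]1CC[C@H]2[C@@]12OC(=O)[C@@](C)([C@H]1[C@@H]3C(=O)O[Si](C)(C)C(C)(C)C)[C@@H](OC(=O)CN(C)C)C=C2 | intermediate
6 | cyclic 1β,2β-osmate(VI) ester of 5 (dative N→Os contact of the glycinate not drawn) | C=C1C[C@]23C[C@H]1CC[C@H]2[C@@]12OC(=O)[C@@](C)([C@H]1[C@@H]3C(=O)O[Si](C)(C)C(C)(C)C)[C@@H](OC(=O)CN(C)C)[C@@H](O[Os]4(=O)=O)[C@H]2O4 | intermediate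
7 | 1β,2β-dihydroxy-GA9 3β-O-(N,N-dimethylglycinate) 7-(tert-butyldimethylsilyl) ester | C=C1C[C@]23C[C@H]1CC[C@H]2[C@@]12OC(=O)[C@@](C)([C@H]1[C@@H]3C(=O)O[Si](C)(C)C(C)(C)C)[C@@H](OC(=O)CN(C)C)[C@@H](O)[C@H]2O | intermediate
8 | GA79 (1β,2β,3β-trihydroxy-GA9; the target gibberellin) | C=C1C[C@]23C[C@H]1CC[C@H]2[C@@]12OC(=O)[C@@](C)([C@H]1[C@@H]3C(=O)O)[C@@H](O)[C@@H](O)[C@H]2O | target

## Summary

Total step count: 4. Longest linear sequence: 4 (from GA3).

## Steps most likely to fail

Step 4 (the proposed new step). The α-amino-ester amine may bind OsO4 too weakly, and on warming free or intermolecularly delivered osmium would attack the 16-methylene first. The fallback uses known chemistry and sets out from 5. K2CO3 in THF–H2O at 0 °C strips both esters to give 13-deoxygibberellic acid F1. Lemieux–Johnson cleavage (OsO4 cat., NaIO4, THF–H2O) then removes only the exocyclic methylene, the usual chemoselectivity in this series, to give 13-deoxygibberellic acid 16-norketone F2. The one remaining alkene is dihydroxylated syn to the free 3β-OH by hydrogen-bond-directed osmylation (OsO4, TMEDA, CH2Cl2, −78 °C) through the osmate–TMEDA chelate F3, which aqueous Na2SO3 cleaves to the 1β,2β,3β-triol 16-norketone F4. Lombardo methylenation (Zn, CH2Br2, TiCl4, excess) restores the 16-methylene and comes back to the route at 8.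

Step 3. Stannyl radicals may engage the allylic lactone or the allylic ester of ring A, or the bridgehead oxalate may fragment sluggishly. The fallback sets out from 3, bypasses 4 and uses a thiocarbonyl radical precursor with a silane chain carrier. Thiocarbonyldiimidazole with DMAP in toluene at 80 °C gives the 13-O-(imidazol-1-ylthiocarbonyl) derivative F5. Barton–McCombie reduction with (Me3Si)3SiH and AIBN in toluene at 90 °C comes back to the route at 5.

Step 1. The silyl ester may not survive the carbodiimide coupling, or the zwitterionic glycine may acylate the hindered 3β-OH poorly. The fallback sets out from 2, now isolated, and builds the glycinate on the alcohol in two stages. Chloroacetic anhydride and pyridine in CH2Cl2 at 0 °C give the 3-O-chloroacetyl silyl ester F6. Displacement of chloride with Me2NH (THF, NaI cat., 0 °C) comes back to the route at 3.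

## Further compounds

F1 | step 4 | 13-deoxygibberellic acid | C=C1C[C@]23C[C@H]1CC[C@H]2[C@@]12OC(=O)[C@@](C)([C@H]1[C@@H]3C(=O)O)[C@@H](O)C=C2
F2 | step 4 | 13-deoxygibberellic acid 16-norketone (17-nor-16-oxo) | O=C1C[C@]23C[C@H]1CC[C@H]2[C@@]12OC(=O)[C@@](C)([C@H]1[C@@H]3C(=O)O)[C@@H](O)C=C2
F3 | step 4 | osmate–TMEDA chelate (1β,2β-osmate(VI) ester of F2) | O=C1C[C@]23C[C@H]1CC[C@H]2[C@@]12OC(=O)[C@@](C)([C@H]1[C@@H]3C(=O)O)[C@@H](O)[C@@H](O[Os-2]45(=O)(=O)[N+](C)(C)CC[N+]4(C)C)[C@H]2O5
F4 | step 4 | 1β,2β,3β-triol 16-norketone (17-nor-16-oxo analogue of 8) | O=C1C[C@]23C[C@H]1CC[C@H]2[C@@]12OC(=O)[C@@](C)([C@H]1[C@@H]3C(=O)O)[C@@H](O)[C@@H](O)[C@H]2O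
F5 | step 3 | 13-O-(imidazol-1-ylthiocarbonyl) derivative of 3 | C=C1C[C@]23C[C@@]1(OC(=S)n4ccnc4)CC[C@H]2[C@@]12OC(=O)[C@@](C)([C@H]1[C@@H]3C(=O)O[Si](C)(C)C(C)(C)C)[C@@H](OC(=O)CN(C)C)C=C2
F6 | step 1 | 3-O-chloroacetyl 7-(tert-butyldimethylsilyl) ester of gibberellic acid | C=C1C[C@]23C[C@@]1(O)CC[C@H]2[C@@]12OC(=O)[C@@](C)([C@H]1[C@@H]3C(=O)O[Si](C)(C)C(C)(C)C)[C@@H](OC(=O)CCl)C=C2
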